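Count what one catalyst makes before it dies.

    gas phase ⇌ dissolved gas, rate k1*(csat - [dissolved gas]) (k1 = 0.0078 /s, csat = 2.4 mM)
    substrate + dissolved gas + free catalyst → free catalyst + product (k2 = 45000 /M²/s)
    substrate + free catalyst → spent catalyst (k3 = 0.61 /M/s)
    dissolved gas + free catalyst ⇌ idle complex, settled at all times (K4 = 84 /M)

substrate 10 mM; gas phase 2.4 mM (held); free catalyst 50 µM; time 8.0 min

- amount of product at 8.0 min, in percent of the substrate charged
- concentration of dissolved gas in solution at 4.0 min, in percent of saturation
- the change that raises the amount of product at 8.0 min, in percent of the substrate charged most ("none" if none brings more than 2 percentage points) (cedar / elm / larch / none)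
- amount of product at 8.0 min, in percent of the substrate charged, after cedar

- cedar: doubling the transfer coefficient of step 1, all else as stated
- elm: doubling the saturation concentration of gas phase, all else as stated
- larch: doubling the amount of free catalyst, all else as stated

- at the start none of the gas is dissolved
- run time (flask): 8.0 min

In the flask the product step and the death step (substrate with free catalyst) both run on substrate and free catalyst, so these cancel from the ratio of their rates. Product made per catalyst lost is therefore 73.8 /mM times the mean [dissolved gas] seen at the deaths. I called this the yield per death. Holding [substrate] at its charge, I reckoned:

catalyst lifetime: 2.73 min, so lost by 8.0 min: 94.6%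

That lifetime is shorter than the run, so I weighted the rising gas by the deaths:

mean gas = saturation × transfer / (transfer + death rate) = 1.35 mM

yield per death 99.4, product 47.0%

The weak link in that line was that it took no dissolved gas away by reaction. With everything as charged, the product step alone gave dissolved gas a half-life of 0.51 min, shorter than the 1.48 min of transfer. So I added that sink below the line, taking catalyst at its death-weighted mean, half the charge:

sink 0.0112 /s, mean gas 0.744 mM

yield per death 54.9, product 26.0%

This yield per death is a turnover number. The same line gave cedar 39.7%, elm 52.0% and larch 35.9%, so I chose elm. A mean describes no single moment, so I reckoned no gas level for the earlier time.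

The forecast gave 31%, 60%, elm and 41.5%, seeing “a race between gas supply and catalyst death”. Its product stood above mine.

The simulation gave 27.4%, 52.1%, elm and 39.0%, with gains of 12 percentage points for cedar, 24 points for elm and 13 points for larch.

The flask had not come to rest at 8.00 min, with free catalyst at 9.19% of the catalyst charged. Ten times as long raised product to 35.6% of the substrate charged, and by then free catalyst stood at 0% and spent catalyst at 100% of the catalyst charged, with substrate at 63.9% of its charge. In the flask, product per spent catalyst read 61.3 at 8.00 min against my 54.9, and 71.1 at 80.0 min.

For the neighbour flask with 2.5 mM of substrate, the same line gave a yield per death of 114, which put the catalyst loss that matched its whole substrate charge at 43.9% of the catalyst charged. Computed, at 8.00 min that neighbour flask stood at 63.7% product of its substrate charge with 35.5% of its catalyst spent, a yield per death of 89.8, and 36% of its substrate was still there.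

The numbers of this flask were set for the occasion; the rest is arithmetic.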